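**The question.** I wanted to know how much target ash holds at 2.5 min, and how near saturation its dissolved gas then stands.

| flask | substrate | gas phase | remark | time |
|---|---|---|---|---|
| ash | 0.010 M | 1.4 mM (held) | the very flask that is asked about, followed so far |  |
| oak | 0.0050 M | 1.4 mM (held) | run made earlier |  |
| flask | 0.010 M | 1.4 mM (held) |  | 2.5 min |

- ash (time / s: target / %): 10.0: 1; 12.0: 0; 20.0: 4; 25.0: 4; 30.0: 5; 40.0: 7; 50.0: 9
- oak (time / min: target / %): 0.200: 3; 0.333: 5; 0.500: 5; 0.667: 8; 1.00: 13; 1.50: 21; 2.50: 24

(scatter of a reading: 2 percentage points)

1. the target standing at 2.5 min, as a percentage of the substrate charged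
2. concentration of dissolved gas in solution at 2.5 min, in percent of saturation

- at the start none of the gas is dissolved
- on the list of suspects stand: dissolved gas + target -> over-reacted product; gas phase <-> dissolved gas; target <-> isomer of the product; 2 dissolved gas -> homo dimer; substrate + dissolved gas -> target

**A puzzle.** Ash carries twice the substrate of oak, yet ash read 7% at 40.0 s and oak 8% at 40.02 s, a gap smaller than the scatter.

**Clearing it.** If substrate + dissolved gas -> target is the step, the fraction of substrate turned per minute is proportional to c(dissolved gas) and contains no c(substrate). This is pseudo-first-order behaviour, and percentages then climb alike wherever c(dissolved gas) matches. Early target readings show that fraction, not the gas level, so I reckoned no saturation.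

**Both ends.** At the early end, I pooled the last ash reading with oak's at 1.00 min. This gave 0.120 min⁻¹, the percentage rate, meaning the fraction of the charge appearing as target per minute. Run straight to 2.5 min, it gives 30.0%. At the late end, oak read 24% at 2.50 min, which is 6 percentage points under that line, so its curve had bent. Joining the ends, I expected ash to follow oak to about 24%.

**The forecast.** It said 22% and 85%, a target lower than oak's 24%, on its ground that “the doubled substrate draws more gas”.

**The result.** The flask gives 23.9% and 70.8%, so the forecast's saturation stood 14 points high.

    dissolved gas + target → over-reacted product (k = 0.250 L mol⁻¹ s⁻¹)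
    gas phase ⇌ dissolved gas, rate k2*(csat - [dissolved gas]) (kL = 0.140 s⁻¹)
    target ⇌ isomer of the product (K = 2.10, k = 0.00510 s⁻¹)
    2 dissolved gas → homo dimer (k = 19.0 L mol⁻¹ s⁻¹)
    substrate + dissolved gas → target (k = 2.90 L mol⁻¹ s⁻¹)

At 2.50 min the flask also holds 9.31% as isomer of the product. The line's 30.0% stands nearer the 33.7% of substrate gone than the target does.

**Second flask.** For the same flask read at 1.5 min, the percentage rate gives 18.0%. The computed target there is 17.2%.

(The readings were generated by integration with constants of no real substance, and the scatter is random.)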